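**Retrosynthetic overview**

1. Feature: central ring B is the cyclohexane CH–CH2–C(CH3)–CH–CH2–CH. Its two directly bonded CH bridgeheads are cis (one shared with cyclopentene ring A, one with cyclopentene ring C), and its quaternary C–CH3 lies 1,4 to the ring-C bridgehead CH. This is the cyclohexene that isoprene and a cyclohex-2-enone give.
2. Last disconnections: the two dioxolanes, then both C(sp2)–cyclopropyl bonds, giving bis(enol triflate) 11 and one cis-cyclopropylzinc reagent (both cyclopropanes of the target have the same absolute configuration).
3. Rings A and C form together from the cis-fused bicyclic 2-methyl-1,3-dione 8 by de Mayo [2+2]/retro-aldol (bonds C(CH3)–C(=O) and CH–CH(CH3)).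
4. Ring B: enantioselective Diels–Alder reaction of isoprene with mono-ketal enone 4 from cyclohexane-1,3-dione. Ring order: dione ring (bought), ring B, then rings A and C.
5. Cyclopropane: copper-catalysed enantioselective syn-carbomagnesiation of 3,3-dimethylcyclopropene (from isobutene), iodine quench.

Key step: step 4

Remark (assumption): the sense of induction in step 4 is assigned from the accepted catalyst model; should it prove opposite, the mirror-image catalyst, equally available, is used. For step 12 both enantiomers of the ligand are available, and one calibration run settles the choice.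

**Route**

Step 1
Reactants: 1 cyclohexane-1,3-dione
Product: 2 1,4-dioxaspiro[4.5]decan-7-one
Conditions: HOCH2CH2OH (1.05 equiv), TsOH·H2O (2 mol %), benzene, reflux, Dean–Stark; distillation
Reagents that add atoms: ethylene glycol, OCCO
Why: Acid-catalysed mono-ketalisation with water removal, in which the enolised dione gives the 2-hydroxyethyl enol ether that closes by 5-exo oxa-Michael addition to the spiro-dioxolane; one equivalent of diol and distillation hold the product at the mono-ketal (no stereocentre).

Step 2
Reactants: 2 1,4-dioxaspiro[4.5]decan-7-one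
Product: 3 (1,4-dioxaspiro[4.5]dec-7-en-7-yloxy)trimethylsilane
Conditions: LiN(i-Pr)2 (1.1 equiv), Me3SiCl (1.3 equiv, internal quench), THF, −78 °C
Reagents that add atoms: chlorotrimethylsilane, C[Si](C)(C)Cl
Why: Kinetic enolate silylation: the amide base takes the less hindered C8–H remote from the ketal, so the enolate that could expel a ketal oxygen by E1cB is not formed.

Step 3
Reactants: 3 (1,4-dioxaspiro[4.5]dec-7-en-7-yloxy)trimethylsilane
Product: 4 1,4-dioxaspiro[4.5]dec-8-en-7-one
Conditions: Pd(OAc)2 (1.05 equiv), MeCN, rt; cold filtration through Et3N-deactivated silica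
Reagents that add atoms: none
Why: Saegusa–Ito oxidation: the silyl enol ether is converted via an oxa-allyl palladium species and β-hydride elimination into the enone at the position fixed in step 2; the neutral work-up guards against aromatisation to a resorcinol ether.

Step 4
Reactants: 4 1,4-dioxaspiro[4.5]dec-8-en-7-one; 5 isoprene
Product: 6 cis-fused Diels–Alder adduct (ketone at the ring-fusion CH, dioxolane, trisubstituted alkene), (4a'S,8a'S)
Conditions: (S)-3,3-diphenyl-1-(2-methylphenyl)tetrahydro-1H,3H-pyrrolo[1,2-c][1,3,2]oxazaborole (20 mol %), AlBr3 (16 mol %), 5 (5 equiv), CH2Cl2, −78 → −40 °C; Et3N quench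
Reagents that add atoms: none
Why: The AlBr3-activated oxazaborolidine binds the enone carbonyl on the lone pair syn to the vinyl C–H and isoprene adds in a concerted, asynchronous, suprafacial [4+2] cycloaddition; the closest known reaction type is the cationic oxazaborolidine-catalysed Diels–Alder reaction of cyclohex-2-enones and quinone monoketals with 2-substituted butadienes. Ring B closes as a six-membered ring by intermolecular [4+2] annulation that forms both bonds at once, enone β-carbon to the diene CH2 next to the methyl-bearing carbon and enone α-carbon to the other diene CH2. The two new CH stereocentres are cis because both bonds form on one face of the ring alkene, and their absolute configuration is set by the catalyst, whose phenyl group screens one face of the bound enone so that the diene should reach the Si face at the α-carbon. The step needs para regiochemistry, secured by pairing the larger HOMO coefficient at the isoprene terminus next to the methylated carbon with the enone β-carbon, and one enantiotopic face, secured by the catalyst; endo/exo is immaterial because the diene termini are unsubstituted. The dioxolane is protected by using less AlBr3 than oxazaborolidine, low temperature and a basic quench, since its ionisation would lead to aromatisation.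

Step 5
Reactants: 6 cis-fused Diels–Alder adduct
Product: 7 (4aS,8aS)-6-methyl-4a,5,8,8a-tetrahydronaphthalene-1,3(2H,4H)-dione
Conditions: 1 M HCl–THF (1:4), 0 °C → rt
Reagents that add atoms: water, O
Why: Acid hydrolysis of the β-keto dioxolane; the released 1,3-dione enolises at once across the two carbonyls, which disfavours enolisation towards the ring-fusion CH, so the cis fusion should survive these mild conditions.

Step 6
Reactants: 7 (4aS,8aS)-6-methyl-4a,5,8,8a-tetrahydronaphthalene-1,3(2H,4H)-dione
Product: 8 (4aS,8aS)-2,6-dimethyl-1,3-dione, drawn as its 3-hydroxy-enone tautomer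
Conditions: NaOH (1.05 equiv), MeI (1.5 equiv), H2O–1,4-dioxane, 50 °C; then dilute HCl
Reagents that add atoms: iodomethane, CI
Why: C-alkylation of the 1,3-dione mono-anion, for which MeI in a water-rich medium favours carbon over oxygen; one equivalent of hydroxide does not deprotonate the ring-fusion CH, so no stereocentre is touched.

Step 7
Reactants: 8 (4aS,8aS)-2,6-dimethyl-1,3-dione (enol form)
Product: 10 tricyclic 1,5-dione (5,7-dimethyltricyclo[4.2.1.1(2,5)]decane-4,8-dione skeleton), via cyclobutanol photoadduct 9 (not isolated)
Conditions: hν (medium-pressure Hg lamp, Pyrex, λ > 290 nm), degassed MeCN (5 mM), rt; then Et3N (cat.), rt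
Reagents that add atoms: none
Why: de Mayo reaction: in the folded cis-fused conformer the enol C=C opposite the ring fusion lies over the ring-B alkene, so excitation gives an intramolecular straight [2+2] (two five-membered rings) to cyclobutanol 9, whose retro-aldol cleavage releases the 1,5-dione; the tether allows bonding only on the ring-B face that carries the dione ring, which sets the quaternary C–CH3 and its CH neighbour, while the new CH(CH3) centre may form as either epimer.

Step 8
Reactants: 10 tricyclic 1,5-dione
Product: 11 bis(enol triflate)
Conditions: KN(SiMe3)2 (2.6 equiv), THF, −78 °C; N-(5-chloropyridin-2-yl)bis(trifluoromethanesulfonyl)imide (2.6 equiv), −78 → 0 °C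
Reagents that add atoms: N-(5-chloropyridin-2-yl)bis(trifluoromethanesulfonyl)imide, O=S(=O)(N(c1ccc(Cl)cn1)S(=O)(=O)C(F)(F)F)C(F)(F)F
Why: Enol triflate formation from the potassium enolates: each ketone can enolise in one direction only (the other α-carbon is quaternary or a bridgehead barred by Bredt's rule), so both triflates form regiospecifically and the CH(CH3) stereocentre is erased.

Step 9
Reactants: 12 isobutene
Product: 13 1,1-dibromo-2,2-dimethylcyclopropane
Conditions: CHBr3 (1 equiv), KOt-Bu (1.1 equiv), 12 (excess), pentane, −20 °C → rt
Reagents that add atoms: bromoform, BrC(Br)Br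
Why: Doering–Hoffmann cyclopropanation: dibromocarbene from α-elimination of bromoform adds to the electron-rich 1,1-disubstituted alkene.

Step 10
Reactants: 13 1,1-dibromo-2,2-dimethylcyclopropane
Product: 14 1-bromo-2,2-dimethylcyclopropane (racemic)
Conditions: Bu3SnH (1.0 equiv), neat, 30–40 °C; distillation
Reagents that add atoms: none
Why: Radical-chain hydrodebromination with a stannane, which stops at the monobromide because the second C–Br bond is reduced much more slowly; the racemic centre is removed in the next step.

Step 11
Reactants: 14 1-bromo-2,2-dimethylcyclopropane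
Product: 15 3,3-dimethylcyclopropene
Conditions: KOt-Bu (1.5 equiv), DMSO, 25 → 60 °C, product distilled into a −78 °C trap and kept as a cold THF solution
Reagents that add atoms: none
Why: 1,2-Dehydrobromination, possible only towards the ring CH2; the gem-dimethyl group blocks ene dimerisation, so the strained alkene can be collected and handled cold.

Step 12
Reactants: 15 3,3-dimethylcyclopropene; 16 2-(2-bromoethyl)-2-methyl-1,3-dioxolane
Product: 19 2-{2-[(1R,3R)-3-iodo-2,2-dimethylcyclopropyl]ethyl}-2-methyl-1,3-dioxolane (cis), via Grignard reagent 17 (not isolated), via cis-cyclopropylmagnesium bromide 18 (not isolated)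
Conditions: 16, Mg, THF, 30 °C; CuBr·SMe2 (5 mol %), DTBM-SEGPHOS (5.5 mol %, the one enantiomer that delivers (1R,3R)-19), 15, Et2O–THF, −40 °C; then I2, THF, −78 °C
Reagents that add atoms: iodine, II
Why: Copper-catalysed enantioselective carbomagnesiation of a 3,3-disubstituted cyclopropene: strain-driven syn addition places the alkyl group and the metal cis, the chiral bisphosphine–copper species chooses between the two enantiotopic faces at each olefinic carbon, and the configurationally stable cyclopropylmagnesium is iodinated with retention.

Step 13
Reactants: 11 bis(enol triflate); 19 cis-iodocyclopropane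
Product: 23 bis-dioxolane of the target, via cyclopropyllithium 20 (not isolated), via cyclopropylzinc chloride 21 (not isolated), via mono-coupled alkenyl triflate 22 (not isolated)
Conditions: 19 (3 equiv), t-BuLi (6 equiv), Et2O–THF, −78 °C; ZnCl2 (3.2 equiv), −78 °C → rt; 11 (1 equiv), Pd(OAc)2 (10 mol %), SPhos (2-dicyclohexylphosphino-2′,6′-dimethoxybiphenyl, 20 mol %), THF, 50 °C
Reagents that add atoms: none
Why: Iodine–lithium exchange, transmetalation to zinc and twofold Negishi coupling all proceed with retention at the cyclopropyl carbon, so the cis (R,R) reagent is carried unchanged into both alkenyl positions; the bulky electron-rich phosphine is chosen for the tetrasubstituted triflate, and the temperature is kept low enough to avoid the homo-1,5-hydrogen shift of cis-alkyl vinylcyclopropanes.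

Step 14
Reactants: 23 bis-dioxolane of the target
Product: 24 CNP0300925.1
Conditions: PPTS (0.3 equiv), acetone–H2O (10:1), 45 °C
Reagents that add atoms: water, O
Why: Mild acid-catalysed acetal hydrolysis, which frees both methyl ketones under conditions too weak to protonate the alkenes next to the cyclopropanes.

**Compound list**

1 | cyclohexane-1,3-dione | O=C1CCCC(=O)C1 | starting material
2 | 1,4-dioxaspiro[4.5]decan-7-one | O=C1CCCC2(C1)OCCO2 | intermediate
3 | (1,4-dioxaspiro[4.5]dec-7-en-7-yloxy)trimethylsilane | C[Si](C)(C)OC1=CCCC2(C1)OCCO2 | intermediate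
4 | 1,4-dioxaspiro[4.5]dec-8-en-7-one | O=C1C=CCC2(C1)OCCO2 | intermediate
5 | isoprene | C=CC(C)=C | starting material
6 | (4a'S,8a'S)-7'-methyl-4a',5',8',8a'-tetrahydro-1'H-spiro[1,3-dioxolane-2,2'-naphthalen]-4'(3'H)-one, cis-fused | O=C1CC2(OCCO2)C[C@@H]2CC(C)=CC[C@H]12 | intermediate
7 | (4aS,8aS)-6-methyl-4a,5,8,8a-tetrahydronaphthalene-1,3(2H,4H)-dione, cis-fused | O=C1CC(=O)C[C@@H]2CC(C)=CC[C@H]12 | intermediate
8 | (4aS,8aS)-3-hydroxy-2,6-dimethyl-4a,5,8,8a-tetrahydronaphthalen-1(4H)-one (enol tautomer of the 2-methyl-1,3-dione) | O=C1C(C)=C(O)C[C@@H]2CC(C)=CC[C@H]12 | intermediate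
9 | tetracyclic cyclobutanol photoadduct (hydroxyl on the cyclobutane carbon bonded to the quaternary C–CH3; ketone beside the methylated cyclobutane carbon) | O[C@]14C[C@@H]2C[C@@]1(C)[C@H]3C[C@@H]2C(=O)[C@@]43C | intermediate
10 | tricyclic 1,5-dione, 5,7-dimethyltricyclo[4.2.1.1(2,5)]decane-4,8-dione skeleton, ring-B centres as in the target, CH(CH3) centre as either epimer | O=C1C[C@@H]2C[C@@]1(C)[C@H]1C[C@@H]2C(=O)C1C | intermediate
11 | bis(enol triflate) of 10 (one trisubstituted, one tetrasubstituted alkenyl triflate) | O=S(=O)(OC1=C[C@@H]2C[C@@]1(C)[C@H]1C[C@@H]2C(OS(=O)(=O)C(F)(F)F)=C1C)C(F)(F)F | intermediate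
12 | isobutene | CC(C)=C | starting material
13 | 1,1-dibromo-2,2-dimethylcyclopropane | CC1(C)CC1(Br)Br | intermediate
14 | 1-bromo-2,2-dimethylcyclopropane (racemic) | CC1(C)CC1Br | intermediate
15 | 3,3-dimethylcyclopropene | CC1(C)C=C1 | intermediate
16 | 2-(2-bromoethyl)-2-methyl-1,3-dioxolane | CC1(CCBr)OCCO1 | starting material
17 | [2-(2-methyl-1,3-dioxolan-2-yl)ethyl]magnesium bromide | CC1(CC[Mg]Br)OCCO1 | intermediate
18 | cis-{2,2-dimethyl-3-[2-(2-methyl-1,3-dioxolan-2-yl)ethyl]cyclopropyl}magnesium bromide | CC1(CC[C@H]2[C@@H]([Mg]Br)C2(C)C)OCCO1 | intermediate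
19 | 2-{2-[(1R,3R)-3-iodo-2,2-dimethylcyclopropyl]ethyl}-2-methyl-1,3-dioxolane (cis) | CC1(CC[C@H]2[C@@H](I)C2(C)C)OCCO1 | intermediate
20 | cis-cyclopropyllithium from 19 | CC1(CC[C@H]2[C@@H]([Li])C2(C)C)OCCO1 | intermediate
21 | cis-cyclopropylzinc chloride from 20 | CC1(CC[C@H]2[C@@H]([Zn]Cl)C2(C)C)OCCO1 | intermediate
22 | mono-coupled alkenyl triflate (cyclopropyl on ring A, triflate on ring C) | CC5(OCCO5)CC[C@H]1[C@@H](C2=C[C@@H]3C[C@@]2(C)[C@H]2C[C@@H]3C(OS(=O)(=O)C(F)(F)F)=C2C)C1(C)C | intermediate
23 | bis(ethylene ketal) of the target | CC5(OCCO5)CC[C@H]1[C@@H](C2=C[C@@H]3C[C@@]2(C)[C@H]2C[C@@H]3C([C@@H]3[C@H](CCC6(C)OCCO6)C3(C)C)=C2C)C1(C)C | intermediate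
24 | CNP0300925.1 | CC(=O)CC[C@H]1[C@@H](C2=C[C@@H]3C[C@@]2(C)[C@H]2C[C@@H]3C([C@@H]3[C@H](CCC(C)=O)C3(C)C)=C2C)C1(C)C | target

**Step count**

Total: 14 steps. Longest linear sequence: 10 steps (steps 1–8, 13, 14); the cyclopropane branch is steps 9–12.

**Steps most likely to fail**

Step 7. The two enol tautomers of 8 interconvert, and the one whose C=C lies next to the ring fusion could close in the crossed sense, or the excited enol could relax without bonding if the folded conformer is thinly populated. Fallback: the chromophore is locked before irradiation. Setting out from 8, acetylation (Ac2O, pyridine) should give the two regioisomeric enol acetates, the wanted one with the acetoxy group on the carbon next to the ring CH2, enol acetate F6, and its regioisomer, enol acetate F7, which is separated and recycled to 8 with K2CO3/MeOH. Irradiation of F6 (Pyrex, MeCN) can then only give the straight adduct, acetoxycyclobutane F8. K2CO3 in MeOH removes the acetate and triggers the retro-aldol, and the route is rejoined at 10.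

Step 4. The dioxolane may ionise under the Lewis acid with aromatisation of the dienophile, or the cycloaddition may be too slow at temperatures the ketal tolerates. Fallback: setting out from 5, the same catalyst is used with commercial cyclohex-2-en-1-one, which carries nothing acid-labile, and the second carbonyl is added afterwards. The cycloaddition should give the cis-fused methyl-octalone F1. LiN(i-Pr)2/Me3SiCl (kinetic, towards the CH2) gives silyl enol ether F2, and Pd(OAc)2 in MeCN gives enone F3. Conjugate borylation (bis(pinacolato)diboron, CuCl, 4,5-bis(diphenylphosphino)-9,9-dimethylxanthene, NaOt-Bu, MeOH, THF) gives β-boryl ketone F4, NaBO3·4H2O gives β-hydroxy ketone F5, and Dess–Martin periodinane gives the dione, rejoining the route at 7.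

Step 12. Discrimination between the two enantiotopic faces at each olefinic carbon of the small, symmetric cyclopropene may be insufficient. Fallback: resolution through a sulfur auxiliary. Setting out from 15 and 16 (via 17), the carbomagnesiation is run with CuBr·SMe2 alone, giving 18 together with its enantiomer, ent-cyclopropylmagnesium bromide F9. Quenching with (1R,2S,5R)-menthyl (S)-p-toluenesulfinate (Andersen substitution, inversion at sulfur) gives two diastereomeric cis-cyclopropyl p-tolyl sulfoxides, separable by chromatography or crystallisation: the one with the needed ring configuration, sulfoxide F10, and the other, sulfoxide F11. Sulfoxide–lithium exchange on F10 (t-BuLi, THF, −78 °C, retention at carbon) followed by I2 returns the route at 19.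

**Further compounds**

F1 | step 4 | cis-fused 6-methyl-3,4,4a,5,8,8a-hexahydronaphthalen-1(2H)-one | O=C1CCC[C@@H]2CC(C)=CC[C@H]12
F2 | step 4 | trimethylsilyl enol ether of F1 (double bond towards the CH2) | C[Si](C)(C)OC1=CCC[C@@H]2CC(C)=CC[C@H]12
F3 | step 4 | cis-fused 6-methyl-4a,5,8,8a-tetrahydronaphthalen-1(4H)-one | O=C1C=CC[C@@H]2CC(C)=CC[C@H]12
F4 | step 4 | β-(pinacolatoboryl) ketone from F3 (boron-bearing carbon as either epimer) | O=C1CC(B2OC(C)(C)C(C)(C)O2)C[C@@H]2CC(C)=CC[C@H]12
F5 | step 4 | β-hydroxy ketone from F4 (carbinol as either epimer) | O=C1CC(O)C[C@@H]2CC(C)=CC[C@H]12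
F6 | step 7 | enol acetate of 8 with acetoxy next to the ring CH2 | O=C1C(C)=C(OC(C)=O)C[C@@H]2CC(C)=CC[C@H]12
F7 | step 7 | regioisomeric enol acetate of 8 with acetoxy next to the ring-fusion CH | CC(=O)OC1=C(C)C(=O)C[C@@H]2CC(C)=CC[C@H]12
F8 | step 7 | acetoxycyclobutane photoadduct (acetate of 9) | CC(=O)O[C@]14C[C@@H]2C[C@@]1(C)[C@H]3C[C@@H]2C(=O)[C@@]43C
F9 | step 12 | enantiomer of cis-cyclopropylmagnesium bromide 18 | CC1(CC[C@@H]2[C@H]([Mg]Br)C2(C)C)OCCO1
F10 | step 12 | (R)-sulfinyl cis-cyclopropyl p-tolyl sulfoxide with the ring configuration of 19 | Cc1ccc(cc1)[S@](=O)[C@@H]1[C@H](CCC2(C)OCCO2)C1(C)C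
F11 | step 12 | (R)-sulfinyl cis-cyclopropyl p-tolyl sulfoxide with the mirror-image ring configuration | Cc1ccc(cc1)[S@](=O)[C@H]1[C@@H](CCC2(C)OCCO2)C1(C)C
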